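**Retrosynthetic overview**
- Chain A, C(quaternary)–(CH2)3–CH(CH3)–CH=CH2, is cut back to a vinyl group on the quaternary carbon. It is rebuilt from vinyl + CO (hydroformylation) + a Z-crotyl unit (asymmetric crotylboration), followed by removal of the carbinol oxygen.
- The ring alkene is traced to an enone. Conjugate reduction/enol triflation and C–O hydrogenolysis turn a 6-tert-alkylcarvone into the 3-substituted p-mentha-1,8-diene.
- Key disconnection: the 6-tert-alkylcarvone is the [3,3] isomer of an allyl dienyl ether. That ether is cut at its C(sp2)–O bond into the kinetic dienyl triflate of (S)-carvone (C10) and (2E,6E)-farnesol (C15). Forming this C–O bond joins the two halves, and its Claisen relay sets the ring C3 and quaternary stereocentres.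
- Rings: the single ring (ring A) and its isopropenyl stereocentre come with (S)-carvone. No ring is formed in the route.

Assumption: the target is taken exactly as drawn by the SMILES, that is ring (1S,6S)-trans, quaternary carbon S, allylic methine S, central chain alkene E.

**Step 1**
Reactants: 1 (S)-(+)-carvone
Product: 3 (3S)-6-methyl-3-(prop-1-en-2-yl)cyclohexa-1,5-dien-1-yl triflate (carvone dienyl triflate), via lithium dienolate 2 (not isolated)
Conditions: LiN(i-Pr)2 (1.1 equiv), THF, −78 °C; PhNTf2 (1.1 equiv), −78 to 0 °C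
Reagents that add atoms: N-phenylbis(trifluoromethanesulfonimide) (PhNTf2), O=S(=O)(N(c1ccccc1)S(=O)(=O)C(F)(F)F)C(F)(F)F
Why: Kinetic alpha-prime deprotonation of the cross-conjugated enone by the hindered amide and O-sulfonylation of the dienolate (enol triflate formation) is standard for carvone and does not touch the isopropenyl-bearing stereocentre.

**Step 2**
Reactants: 3 carvone dienyl triflate; 4 (2E,6E)-farnesol
Product: 6 (5S,6S)-2-methyl-5-(prop-1-en-2-yl)-6-[(3R,6E)-3,7,11-trimethyldodeca-1,6,10-trien-3-yl]cyclohex-2-en-1-one, via allyl dienyl ether 5 (not isolated)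
Conditions: [Pd(allyl)Cl]2 (2.5 mol %), RockPhos (6 mol %), Cs2CO3 (1.5 equiv), 4 Å MS, toluene, 80 °C, 6 h; then 110 °C, 12 h
Reagents that add atoms: none
Why: Proposed new method: oxidative addition of the dienyl triflate to zerovalent palladium bearing a very bulky biaryl phosphine, carbonate-assisted exchange of triflate for the farnesyl alkoxide and C(sp2)–O reductive elimination (made faster than beta-hydride elimination by the ligand bulk) should give ether 5, whose 2-vinyl-substituted oxa-diene then undergoes a suprafacial Claisen [3,3] shift through a chair on the ring face anti to the isopropenyl group, with the E-alkene placing the homogeranyl chain pseudo-equatorial and the methyl pseudo-axial so that C6 (S, trans to isopropenyl) and the quaternary carbon (R) are set together; the closest known reaction types are the palladium-catalysed etherification of aryl halides with primary alcohols and the copper-catalysed vinyl iodide/allylic alcohol coupling–Claisen domino, neither of which has been shown for an enone-derived dienyl triflate and an allylic alcohol.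

**Step 3**
Reactants: 6 the 6-tert-alkylcarvone
Product: 8 (5S,6S)-2-methyl-5-(prop-1-en-2-yl)-6-[(3R,6E)-3,7,11-trimethyldodeca-1,6,10-trien-3-yl]cyclohex-1-en-1-yl triflate, via lithium enolate 7 (not isolated)
Conditions: LiBH(s-Bu)3 (1.1 equiv), THF, −78 °C; PhNTf2 (1.3 equiv), −78 °C to rt
Reagents that add atoms: N-phenylbis(trifluoromethanesulfonimide) (PhNTf2), O=S(=O)(N(c1ccccc1)S(=O)(=O)C(F)(F)F)C(F)(F)F
Why: The bulky borohydride adds hydride 1,4 to this cyclohexenone (no extra beta substituent, carbonyl shielded by the tert-alkyl neighbour) and the regiodefined enolate is trapped on oxygen (conjugate reduction–enol triflation), which fixes the future ring alkene position without touching any stereocentre.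

**Step 4**
Reactants: 8 the enol triflate
Product: 9 (3S,4S)-1-methyl-4-(prop-1-en-2-yl)-3-[(3R,6E)-3,7,11-trimethyldodeca-1,6,10-trien-3-yl]cyclohex-1-ene
Conditions: Pd(OAc)2 (5 mol %), PPh3 (12 mol %), HCO2H (3 equiv), Et3N (4 equiv), DMF, 60 °C
Reagents that add atoms: none
Why: Palladium-catalysed formate hydrogenolysis of a vinyl triflate (oxidative addition, formate decarboxylation to a palladium hydride, C–H reductive elimination) replaces OTf by H with retention of the alkene position and leaves the isolated alkenes and all stereocentres unchanged.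

**Step 5**
Reactants: 9 the C25 hydrocarbon
Product: 10 (4R,7E)-4,8,12-trimethyl-4-[(1S,6S)-3-methyl-6-(prop-1-en-2-yl)cyclohex-2-en-1-yl]trideca-7,11-dienal
Conditions: Rh(acac)(CO)2 (1 mol %), PPh3 (10 mol %), CO/H2 (1:1, 20 bar), toluene, 60 °C
Reagents that add atoms: carbon monoxide, [C-]#[O+]
Why: Rhodium-catalysed hydroformylation is far faster for the monosubstituted vinyl group than for 1,1-disubstituted or trisubstituted alkenes, and the adjacent quaternary carbon excludes the branched isomer (Keulemans rule), so only the linear aldehyde forms and no stereocentre is touched.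

**Step 6**
Reactants: 10 the aldehyde; 11 cis-2-butene
Product: 14 (3R,4R,7R,10E)-3,7,11,15-tetramethyl-7-[(1S,6S)-3-methyl-6-(prop-1-en-2-yl)cyclohex-2-en-1-yl]hexadeca-1,10,14-trien-4-ol, via (Z)-crotylborane 12 (not isolated), via borinate ester 13 (not isolated)
Conditions: 11, n-BuLi, KOt-Bu, THF, −78 to −45 °C; (−)-Ipc2BOMe, −78 °C; BF3·OEt2; 10, −78 °C, 4 h; then 3 M NaOH, 30 % H2O2, rt
Reagents that add atoms: none
Why: Brown asymmetric crotylboration runs through a closed Zimmerman–Traxler chair in which the Z-crotyl geometry gives the syn adduct and the isopinocampheyl groups derived from (+)-alpha-pinene direct attack to the Si face of the aldehyde, so the methyl-bearing carbon (3R here, 3S in the target once the neighbouring oxygen is gone) is set by reagent control independent of the remote stereocentres.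

**Step 7**
Reactants: 14 the homoallylic alcohol
Product: 15 O-[(3R,4R,7R,10E)-hexadecatrien-4-yl] 1H-imidazole-1-carbothioate of 14
Conditions: 1,1'-thiocarbonyldiimidazole (1.5 equiv), DMAP (0.2 equiv), ClCH2CH2Cl, 70 °C
Reagents that add atoms: 1,1'-thiocarbonyldiimidazole, S=C(n1ccnc1)n1ccnc1
Why: Thioacyl transfer to the secondary hydroxyl (first half of the Barton–McCombie deoxygenation) takes place at oxygen only, so no stereocentre is affected.

**Step 8**
Reactants: 15 the imidazolyl thiocarbonate
Product: 16 (3S,4S)-1-methyl-4-(prop-1-en-2-yl)-3-[(3S,7S,10E)-3,7,11,15-tetramethylhexadeca-1,10,14-trien-7-yl]cyclohex-1-ene (target)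
Conditions: Bu3SnH (3 equiv, 0.5 M), AIBN (0.15 equiv), toluene, 100 °C
Reagents that add atoms: none
Why: In the Barton–McCombie radical deoxygenation the stannyl radical adds to C=S, the secondary C–O bond fragments and the alkyl radical is quenched by concentrated Bu3SnH faster than 3-exo vinyl migration or 6-exo cyclisation, which erases only the carbinol centre and leaves the four target stereocentres intact.

**Compound list**
1 | (S)-(+)-carvone | CC1=CC[C@@H](CC1=O)C(C)=C | starting material
2 | lithium (3S)-6-methyl-3-(prop-1-en-2-yl)cyclohexa-1,5-dien-1-olate | C1=C([O-])C(C)=CC[C@@H]1C(=C)C.[Li+] | intermediate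
3 | (3S)-6-methyl-3-(prop-1-en-2-yl)cyclohexa-1,5-dien-1-yl trifluoromethanesulfonate | C1=C(OS(=O)(=O)C(F)(F)F)C(C)=CC[C@@H]1C(=C)C | intermediate
4 | (2E,6E)-farnesol | CC(C)=CCC/C(C)=C/CC/C(C)=C/CO | starting material
5 | (5S)-2-methyl-5-(prop-1-en-2-yl)-3-{[(2E,6E)-3,7,11-trimethyldodeca-2,6,10-trien-1-yl]oxy}cyclohexa-1,3-diene | C1=C(OC/C=C(\C)CC/C=C(\C)CCC=C(C)C)C(C)=CC[C@@H]1C(=C)C | intermediate
6 | (5S,6S)-2-methyl-5-(prop-1-en-2-yl)-6-[(3R,6E)-3,7,11-trimethyldodeca-1,6,10-trien-3-yl]cyclohex-2-en-1-one | C=C[C@@](C)(CC/C=C(\C)CCC=C(C)C)[C@H]1C(=O)C(C)=CC[C@@H]1C(=C)C | intermediate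
7 | lithium enolate from 1,4-reduction of 6 | C=C[C@@](C)(CC/C=C(\C)CCC=C(C)C)[C@H]1C([O-])=C(C)CC[C@@H]1C(=C)C.[Li+] | intermediate
8 | (5S,6S)-2-methyl-5-(prop-1-en-2-yl)-6-[(3R,6E)-3,7,11-trimethyldodeca-1,6,10-trien-3-yl]cyclohex-1-en-1-yl trifluoromethanesulfonate | C=C[C@@](C)(CC/C=C(\C)CCC=C(C)C)[C@H]1C(OS(=O)(=O)C(F)(F)F)=C(C)CC[C@@H]1C(=C)C | intermediate
9 | (3S,4S)-1-methyl-4-(prop-1-en-2-yl)-3-[(3R,6E)-3,7,11-trimethyldodeca-1,6,10-trien-3-yl]cyclohex-1-ene | C=C[C@@](C)(CC/C=C(\C)CCC=C(C)C)[C@H]1C=C(C)CC[C@@H]1C(=C)C | intermediate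
10 | (4R,7E)-4,8,12-trimethyl-4-[(1S,6S)-3-methyl-6-(prop-1-en-2-yl)cyclohex-2-en-1-yl]trideca-7,11-dienal | O=CCC[C@@](C)(CC/C=C(\C)CCC=C(C)C)[C@H]1C=C(C)CC[C@@H]1C(=C)C | intermediate
11 | cis-2-butene | C/C=C\C | starting material
12 | (Z)-crotylbis(isopinocampheyl)borane, Ipc from (+)-alpha-pinene | C/C=C\CB([C@@H]1C[C@@H]2C[C@H]([C@H]1C)C2(C)C)[C@@H]1C[C@@H]2C[C@H]([C@H]1C)C2(C)C | intermediate
13 | bis(isopinocampheyl)borinate ester of 14 | C=C[C@@H](C)[C@H](OB([C@@H]2C[C@@H]3C[C@H]([C@H]2C)C3(C)C)[C@@H]2C[C@@H]3C[C@H]([C@H]2C)C3(C)C)CC[C@@](C)(CC/C=C(\C)CCC=C(C)C)[C@H]1C=C(C)CC[C@@H]1C(=C)C | intermediate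
14 | (3R,4R,7R,10E)-3,7,11,15-tetramethyl-7-[(1S,6S)-3-methyl-6-(prop-1-en-2-yl)cyclohex-2-en-1-yl]hexadeca-1,10,14-trien-4-ol | C=C[C@@H](C)[C@H](O)CC[C@@](C)(CC/C=C(\C)CCC=C(C)C)[C@H]1C=C(C)CC[C@@H]1C(=C)C | intermediate
15 | O-alkyl 1H-imidazole-1-carbothioate of 14 | C=C[C@@H](C)[C@H](OC(=S)n2ccnc2)CC[C@@](C)(CC/C=C(\C)CCC=C(C)C)[C@H]1C=C(C)CC[C@@H]1C(=C)C | intermediate
16 | (3S,4S)-1-methyl-4-(prop-1-en-2-yl)-3-[(3S,7S,10E)-3,7,11,15-tetramethylhexadeca-1,10,14-trien-7-yl]cyclohex-1-ene (CNP0208273.1) | C=C[C@@H](C)CCC[C@@](C)(CC/C=C(\C)CCC=C(C)C)[C@H]1C=C(C)CC[C@@H]1C(=C)C | target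

Total step count: 8. Longest linear sequence: 8 steps (1 to 16).

**Steps most likely to fail**

Step 2 (the new step). There are three risks:
- Beta-hydride elimination of the palladium alkoxide, giving farnesal and the reduced diene.
- S–O cleavage of the triflate by alkoxide.
- Leakage through a boat transition state, which gives the quaternary epimer; this would be separated at 6.

The fallback uses known chemistry and sets out from 3. Miyaura borylation (B2pin2, PdCl2(PPh3)2, PPh3, KOPh, toluene, 50 °C) gives the dienyl pinacol boronate F1. This is joined to 4 by the copper-promoted oxidative coupling established for vinyl and dienyl boronates with allylic alcohols (Cu(OAc)2, Et3N, air, rt). The product is ether 5, now isolated, where the fallback comes back to the route. Heating in toluene at 110 °C carries it on to 6.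

Step 3. O-triflation of an enolate flanked by a methyl-bearing and a tert-alkyl-bearing carbon may be slow, some 1,2-reduction is possible, and the derived triflate could undergo Heck cyclisation in step 4. The fallback replaces the C–O hydrogenolysis logic by a C=N based alkene walk and sets out from 6.
- Condensation with TsNHNH2 (EtOH, cat. TsOH, 50 °C) gives the tosylhydrazone F2.
- Catecholborane (CHCl3, −10 °C to rt) reduces it 1,2 to the allylic tosylhydrazine F3.
- NaOAc·3H2O at reflux expels sulfinate to give the allylic diazene F4.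
- F4 loses nitrogen by a retro-ene shift that delivers hydrogen to the former beta carbon, and the route is rejoined at 9.

Step 5. The vinyl group sits on a very crowded quaternary carbon, so its rate advantage over the isopropenyl group may shrink. The fallback builds the extra carbon through boron and sets out from 9.
- Hydroboration with HBpin ([Ir(cod)Cl]2, dppe, CH2Cl2, rt), which accepts only the monosubstituted alkene, gives the primary pinacol boronate F5.
- Matteson homologation with LiCHCl2 (CH2Cl2, LiN(i-Pr)2, THF, −100 °C, then ZnCl2) gives the alpha-chloro boronate F6.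
- Buffered oxidation (NaBO3·4H2O, THF/H2O) collapses F6 to the aldehyde, and the route is rejoined at 10.

**Further compounds**
F1 | step 2 | 2-[(3S)-6-methyl-3-(prop-1-en-2-yl)cyclohexa-1,5-dien-1-yl]-4,4,5,5-tetramethyl-1,3,2-dioxaborolane | C1=C(B2OC(C)(C)C(C)(C)O2)C(C)=CC[C@@H]1C(=C)C
F2 | step 3 | p-toluenesulfonylhydrazone of 6 | C=C[C@@](C)(CC/C=C(\C)CCC=C(C)C)[C@H]1C(=NNS(=O)(=O)c2ccc(C)cc2)C(C)=CC[C@@H]1C(=C)C
F3 | step 3 | allylic N'-tosylhydrazine from 1,2-reduction of F2 | C=C[C@@](C)(CC/C=C(\C)CCC=C(C)C)[C@H]1C(NNS(=O)(=O)c2ccc(C)cc2)C(C)=CC[C@@H]1C(=C)C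
F4 | step 3 | allylic diazene | C=C[C@@](C)(CC/C=C(\C)CCC=C(C)C)[C@H]1C(N=N)C(C)=CC[C@@H]1C(=C)C
F5 | step 5 | primary pinacol boronate from anti-Markovnikov hydroboration of 9 | CC1(C)OB(CC[C@@](C)(CC/C=C(\C)CCC=C(C)C)[C@H]2C=C(C)CC[C@@H]2C(=C)C)OC1(C)C
F6 | step 5 | alpha-chloro pinacol boronate (epimer mixture at CHCl) | CC1(C)OB(C(Cl)CC[C@@](C)(CC/C=C(\C)CCC=C(C)C)[C@H]2C=C(C)CC[C@@H]2C(=C)C)OC1(C)C
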